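Slowness makes this flask readable: target leaks away gradually enough that the leak can be read late and carried back to the peak.

| setting | winter | midnight | flask |
|---|---|---|---|
| substrate | 13 mM (fed, over 20 min) | 30 mM (fed, over 20 min) | 20 mM (fed, over 20 min) |
| first nucleophile | 2 equiv | 2 equiv | 2.00 equiv |
| second nucleophile | 1.5 equiv | 1.5 equiv | 1.50 equiv |
| remark | run made earlier; the fed solution adds 1.0 times the starting volume | run made earlier; the fed solution adds 1.0 times the starting volume | the fed solution adds 1.0 times the starting volume |
| time |  |  | 3.0 h |
- winter (time / min: target / %, substrate / %): 6.00: 10.8, 16.5; 15.0: 38.1, 22.4; 40.0: 44.7, 0.4; 120: 13.7, 0.6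
- midnight (time / min: target / %, substrate / %): 6.00: 11.3, 17.0; 15.0: 39.9, 22.3; 40.0: 45.9, 0.6; 120: 13.4, 0.1

(standard deviation of a reading: 0.3 percentage points)
- amounts are per litre of the starting volume; all of the dose is in the solution fed
- steps under discussion: first nucleophile + intermediate <-> target; substrate -> intermediate; second nucleophile + intermediate -> other capture product
- percentages count the whole charge, also what has not yet gone in
* time up to 3.0 h at which target stands highest
* the amount of target, in percent of the substrate charged, at that time

The first rung is substrate. During the feed it freezes at a plateau where conversion matches feed, so the winter reading at 15.0 min gives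

k = 0.223 min⁻¹, a lifetime of 4.48 min, shorter than the feed.

The next rung is the leak. If target and intermediate equilibrate while the second nucleophile drains intermediate, the leak is pseudo-first-order with a constant proportional to [second nucleophile]/[first nucleophile]. That ratio carries no concentration, and the runs at 13 mM and 30 mM differ by 1.2 percentage points at 40.0 min. In the winter run target is read to fall at 0.0148 min⁻¹ while the ratio, counted with whatever is not target taken as other capture product, goes from 0.610 to 0.342. So

0.0311 min⁻¹

is the leak coefficient, the leak constant per unit of that ratio. Frozen at the charged ratio, the leak constant of the flask is estimated at 0.0233 min⁻¹, a lifetime of 42.9 min, longer than both clocks above.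

The reckoning here lets target plus substrate fall at that constant after the feed. Carried back from 40.0 min, the two runs then put that sum, as an estimate for the flask, at

73.0% at the end of the feed.

In this reckoning target peaks when conversion equals the leak, 5.40 min later:

0.423 h, 57.6%.

The forecast, 0.41 h and 57%, stepped forward “until formation equals loss”, and its time differs slightly from this one.

The flask gives 0.409 h and 58.2%.

    first nucleophile + intermediate ⇌ target (K = 939 M⁻¹, k = 7.24 M⁻¹ s⁻¹)
    substrate → intermediate (k = 0.00357 s⁻¹)
    second nucleophile + intermediate → other capture product (k = 0.606 M⁻¹ s⁻¹)

From the simulated 19.7% at 1.50 h, the leak coefficient with the simulated ratios carries the flask to 7.51% at 3.00 h, against 6.77% simulated. The flask's ratio at 3.00 h gives a leak of 0.551 h⁻¹. The neighbour charged with 0.380 equiv of second nucleophile keeps 4.14% of that charge at 3.00 h, so the same coefficient gives it 0.0208 h⁻¹, far slower. That neighbour holds 36.4% of other capture product and 59.1% of target.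

Readings and results stem from a simulated flask for substances that don't exist; noise was put on by code.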